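**Retrosynthetic overview**

1. The route rests on the C1–C2–C3 oxygen triad of the cyclohexene ring: the oxirane oxygen on quaternary C1 (which carries C7, CH2OBz) and the C2 hydroxyl share one face, the C3 benzoate lies on the other. That is the imprint of a C2–C3 oxirane syn to the C1 oxygen, opened at C3 with inversion; without these oxygens the ring is a Cs-symmetric cyclohexa-2,5-dien-1-ol.
2. 18 ⇒ 17: the C1–O–C6 oxirane is closed last, by the C1 alkoxide displacing an anti C6 mesylate. 17 ⇒ 15 ⇒ 12 ⇒ 11: C5=C6 is transposed to C4=C5 with oxygen at C6 (anti oxirane, selenide opening at C5, selenoxide elimination).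
3. 11 ⇒ 10 ⇒ 9: benzoate opens the C2–C3 oxirane at C3. 9 ⇒ 8: hydroxyl-directed, catalyst-controlled epoxidation of one of the two enantiotopic alkenes of the achiral dienol sets C1, C2 and C3.
4. 8 ⇒ benzoic acid 1 (Birch reduction, esterification, enolate hydroxylation, reduction) and benzoyl chloride 7.
5. Ring order: carbocycle from the arene; C2–C3 oxirane (step 6, opened in step 7); dioxolane (step 8, temporary); C5–C6 oxirane (step 9, temporary); C1–C6 oxirane (step 14).

Key step: step 6

Remark on numbering: C1 is the quaternary carbon bearing C7, C2 the carbinol carbon, C3 the benzoate carbon, then C4, C5, C6 round the ring. The β face is the face of the C1 oxygen, the α face that of C7. Descriptors of intermediates use this numbering.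

Assumption: the sense in which the hafnium bis-hydroxamate catalyst selects between the enantiotopic alkenes of a cyclohexa-2,5-dien-1-ol cannot be predicted. Both ligand antipodes are available, and the one that gives (1R,2R,3R)-9 is to be found in a small-scale trial.

**Route**

Step 1
Reactants: 1 benzoic acid
Product: 2 cyclohexa-2,5-diene-1-carboxylic acid
Conditions: Na, NH3 (l), EtOH, −78 → −33 °C; NH4Cl; then cold 1 M HCl
Reagents that add atoms: none
Why: Birch reduction, in which the carboxylate directs protonation to the ipso and para carbons and so should give the unconjugated 1,4-dihydro acid.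

Step 2
Reactants: 2 cyclohexa-2,5-diene-1-carboxylic acid
Product: 3 methyl cyclohexa-2,5-diene-1-carboxylate
Conditions: MeI, K2CO3, DMF, 0 °C → rt
Reagents that add atoms: iodomethane, CI
Why: SN2 O-alkylation of the carboxylate under mild base, which avoids the acid that could move the diene into conjugation.

Step 3
Reactants: 3 methyl cyclohexa-2,5-diene-1-carboxylate
Product: 5 methyl 1-hydroxycyclohexa-2,5-diene-1-carboxylate, via potassium dienolate 4 (not isolated)
Conditions: KN(SiMe3)2, THF, −78 °C; then 2-(phenylsulfonyl)-3-phenyloxaziridine, −78 °C; NH4Cl (aq)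
Reagents that add atoms: 2-(phenylsulfonyl)-3-phenyloxaziridine, O=S(=O)(c1ccccc1)N1OC1c1ccccc1
Why: Davis oxidation of the cross-conjugated ester dienolate, which should react at its α-carbon (C1) as it does in Birch-type alkylations, the potassium counter-ion suppressing addition to the sulfonimine by-product; no stereocentre is formed.

Step 4
Reactants: 5 methyl 1-hydroxycyclohexa-2,5-diene-1-carboxylate
Product: 6 1-(hydroxymethyl)cyclohexa-2,5-dien-1-ol
Conditions: LiAlH4, THF, 0 °C; then aq. potassium sodium tartrate
Reagents that add atoms: none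
Why: hydride reduction of the ester to the primary alcohol leaves the isolated alkenes alone, and the non-acidic work-up protects the doubly allylic tertiary alcohol from dehydrative aromatisation.

Step 5
Reactants: 6 1-(hydroxymethyl)cyclohexa-2,5-dien-1-ol; 7 benzoyl chloride
Product: 8 (1-hydroxycyclohexa-2,5-dien-1-yl)methyl benzoate
Conditions: BzCl (1.05 equiv), pyridine, CH2Cl2, −20 → 0 °C; NaHCO3 work-up; chromatography on Et3N-deactivated silica
Reagents that add atoms: benzoyl chloride (7), O=C(Cl)c1ccccc1
Why: nucleophilic acyl substitution, in which the primary hydroxyl is acylated far faster than the hindered tertiary one while the basic medium keeps the acid-labile dienol intact.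

Step 6
Reactants: 8 (1-hydroxycyclohexa-2,5-dien-1-yl)methyl benzoate
Product: 9 (1R,2R,3R)-1-(benzoyloxymethyl)-2,3-epoxycyclohex-5-en-1-ol (oxirane on the β face, syn to the C1 hydroxyl)
Conditions: Hf(OtBu)4 (10 mol%), trans-N,N'-dihydroxy-N,N'-bis(diphenylacetyl)cyclohexane-1,2-diamine (12 mol%, the enantiomer that leads to (1R,2R,3R)-9), cumene hydroperoxide (1.2 equiv), DMPU (20 mol%), 4 Å MS, toluene, 0 °C
Reagents that add atoms: cumene hydroperoxide, CC(C)(OO)c1ccccc1
Why: Proposed new method: the C1 hydroxyl should exchange onto the tetravalent hafnium centre held by the C2-symmetric bis-hydroxamate, the hydroperoxide binds to the same metal, and its distal oxygen is passed in one concerted step to the alkene lying under the metal, so that both C–O bonds form together on the face of the C1–O bond. The closest known reactions are the hydroxyl-directed asymmetric epoxidations of tertiary allylic alcohols with hafnium or vanadium bis-hydroxamic acid catalysts and the titanium tartrate desymmetrisation of dialkenyl carbinols; new here is the choice between the two enantiotopic ring alkenes of a cyclohexa-2,5-dien-1-ol. The oxirane closes by suprafacial [2+1] oxygen-atom transfer to the cis C2=C3 bond, which makes the ring fusion cis by necessity. C2 and C3 follow from syn delivery by the metal-bound C1 oxygen, and C1 becomes a stereocentre only through the ligand's choice of alkene, so the chiral pocket fixes the absolute configuration of all three. The step needs enantiotopic-group selection, syn delivery and mono-epoxidation: the ligand sphere and the binding of the only free hydroxyl of 8 should secure the first two and the limited hydroperoxide the third, while any minor enantiomer, whose remaining alkene is the one the catalyst prefers, should be drained to the bis-epoxide so that the optical purity of 9 is expected to rise with conversion. DMPU, molecular sieves and 0 °C keep the medium free of protic and strong Lewis acid, which would dehydrate 8 to benzyl benzoate.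

Step 7
Reactants: 9 (1R,2R,3R)-1-(benzoyloxymethyl)-2,3-epoxycyclohex-5-en-1-ol; 1 benzoic acid
Product: 10 [3α-(benzoyloxy)-1β,2β-dihydroxycyclohex-5-en-1-yl]methyl benzoate
Conditions: Ti(OiPr)4 (1.5 equiv), PhCO2H (1.5 equiv), CH2Cl2, rt; aq. potassium sodium tartrate
Reagents that add atoms: benzoic acid (1), O=C(O)c1ccccc1
Why: titanium-mediated C3-selective opening of a 2,3-epoxy alcohol, in which the metal bridges the C1 oxygen and the oxirane and benzoate attacks C3, the carbon away from the quaternary oxygen-bearing C1, with SN2 inversion, giving the C3 benzoate α and leaving the C2 hydroxyl β, cis to the C1 hydroxyl.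

Step 8
Reactants: 10 [3α-(benzoyloxy)-1β,2β-dihydroxycyclohex-5-en-1-yl]methyl benzoate
Product: 11 [3α-(benzoyloxy)-1β,2β-(isopropylidenedioxy)cyclohex-5-en-1-yl]methyl benzoate
Conditions: 2,2-dimethoxypropane, pyridinium p-toluenesulfonate (cat.), CH2Cl2, rt
Reagents that add atoms: 2,2-dimethoxypropane, COC(C)(C)OC
Why: acid-catalysed transketalisation closes the cis-fused dioxolane on the cis C1/C2 diol, under acid mild enough for the tertiary allylic carbinol and the benzoates.

Step 9
Reactants: 11 [3α-(benzoyloxy)-1β,2β-(isopropylidenedioxy)cyclohex-5-en-1-yl]methyl benzoate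
Product: 12 [3α-(benzoyloxy)-5α,6α-epoxy-1β,2β-(isopropylidenedioxy)cyclohexyl]methyl benzoate
Conditions: mCPBA, NaHCO3, CH2Cl2, 0 °C → rt
Reagents that add atoms: 3-chloroperbenzoic acid, OOC(=O)c1cccc(Cl)c1
Why: Prilezhaev epoxidation under substrate control: with both hydroxyls masked no hydrogen-bond direction remains, and in the favoured half-chair (C2–O and C3–OBz equatorial, C1–O pseudoaxial) the dioxolane with its inward methyl shields the β face, so the peracid should add to the α face and set C5 and C6 anti to the C1 oxygen.

Step 10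
Reactants: 12 [3α-(benzoyloxy)-5α,6α-epoxy-1β,2β-(isopropylidenedioxy)cyclohexyl]methyl benzoate
Product: 13 [3α-(benzoyloxy)-6α-hydroxy-1β,2β-(isopropylidenedioxy)-5β-(phenylselanyl)cyclohexyl]methyl benzoate
Conditions: (PhSe)2, NaBH4, EtOH, 0 °C → rt; then 12 in THF, rt
Reagents that add atoms: diphenyl diselenide, c1ccc(cc1)[Se][Se]c1ccccc1
Why: SN2 opening of the oxirane by benzeneselenolate at C5, the carbon away from quaternary C1 and the one that gives the trans-diaxial product with all large groups equatorial (Fürst–Plattner rule), which inverts C5 and leaves the C6 hydroxyl α.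

Step 11
Reactants: 13 [3α-(benzoyloxy)-6α-hydroxy-1β,2β-(isopropylidenedioxy)-5β-(phenylselanyl)cyclohexyl]methyl benzoate
Product: 15 [3α-(benzoyloxy)-6α-hydroxy-1β,2β-(isopropylidenedioxy)cyclohex-4-en-1-yl]methyl benzoate, via selenoxide 14 (not isolated)
Conditions: mCPBA (1.0 equiv), CH2Cl2, −78 °C; then iPr2NH, −78 °C → rt
Reagents that add atoms: none
Why: selenide oxidation followed by syn selenoxide elimination, which takes the syn hydrogen at C4 and not the one on the carbinol carbon C6 (β-hydroxy selenoxides eliminate away from the hydroxyl), giving the C4=C5 alkene and the allylic C6 alcohol with C6 untouched.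

Step 12
Reactants: 15 [3α-(benzoyloxy)-6α-hydroxy-1β,2β-(isopropylidenedioxy)cyclohex-4-en-1-yl]methyl benzoate
Product: 16 [3α-(benzoyloxy)-1β,2β-(isopropylidenedioxy)-6α-(methylsulfonyloxy)cyclohex-4-en-1-yl]methyl benzoate
Conditions: Ms2O, pyridine, CH2Cl2, 0 °C
Reagents that add atoms: methanesulfonic anhydride, CS(=O)(=O)OS(C)(=O)=O
Why: O-sulfonylation of the only free hydroxyl with retention at C6, the anhydride being chosen so that no chloride is present to displace the allylic sulfonate.

Step 13
Reactants: 16 [3α-(benzoyloxy)-1β,2β-(isopropylidenedioxy)-6α-(methylsulfonyloxy)cyclohex-4-en-1-yl]methyl benzoate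
Product: 17 [3α-(benzoyloxy)-1β,2β-dihydroxy-6α-(methylsulfonyloxy)cyclohex-4-en-1-yl]methyl benzoate
Conditions: CF3CO2H–H2O (9:1), CH2Cl2, 0 °C
Reagents that add atoms: none
Why: acid hydrolysis of the isopropylidene ketal, which benzoates and the mesylate should survive at 0 °C because ionisation of the allylic sulfonate is disfavoured by the C–O bonds at C1 and C3 and the cis C7 benzoate cannot take part from the rear.

Step 14
Reactants: 17 [3α-(benzoyloxy)-1β,2β-dihydroxy-6α-(methylsulfonyloxy)cyclohex-4-en-1-yl]methyl benzoate
Product: 18 (−)-pipoxide, [(1R,2R,3S,6S)-3-(benzoyloxy)-2-hydroxy-7-oxabicyclo[4.1.0]hept-4-en-1-yl]methyl benzoate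
Conditions: DBU, CH2Cl2, 0 °C → rt
Reagents that add atoms: none
Why: intramolecular Williamson-type oxirane closure (3-exo-tet), in which the C1 oxygen, anti-periplanar to the α C6 mesylate in the half-chair with C1–O axial, displaces it with inversion so that the oxirane oxygen ends β at C1 and C6, cis to the C2 hydroxyl, while the non-nucleophilic base in an aprotic solvent spares the benzoates.

**Compound list**

1 | benzoic acid | O=C(O)c1ccccc1 | starting material
2 | cyclohexa-2,5-diene-1-carboxylic acid | OC(=O)C1C=CCC=C1 | intermediate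
3 | methyl cyclohexa-2,5-diene-1-carboxylate | COC(=O)C1C=CCC=C1 | intermediate
4 | potassium dienolate of 3 (not isolated) | COC([O-])=C1C=CCC=C1.[K+] | intermediate
5 | methyl 1-hydroxycyclohexa-2,5-diene-1-carboxylate | COC(=O)C1(O)C=CCC=C1 | intermediate
6 | 1-(hydroxymethyl)cyclohexa-2,5-dien-1-ol | OCC1(O)C=CCC=C1 | intermediate
7 | benzoyl chloride | O=C(Cl)c1ccccc1 | starting material
8 | (1-hydroxycyclohexa-2,5-dien-1-yl)methyl benzoate (achiral) | OC1(COC(=O)c2ccccc2)C=CCC=C1 | intermediate
9 | (1R,2R,3R)-1-(benzoyloxymethyl)-2,3-epoxycyclohex-5-en-1-ol, β oxirane syn to C1–OH | O[C@@]1(COC(=O)c2ccccc2)C=CC[C@H]2O[C@H]21 | intermediate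
10 | [3α-(benzoyloxy)-1β,2β-dihydroxycyclohex-5-en-1-yl]methyl benzoate | O[C@@]1(COC(=O)c2ccccc2)C=CC[C@H](OC(=O)c2ccccc2)[C@H]1O | intermediate
11 | 1,2-O-isopropylidene acetal of 10 | O1[C@@]2(COC(=O)c3ccccc3)C=CC[C@H](OC(=O)c3ccccc3)[C@H]2OC1(C)C | intermediate
12 | 5α,6α-epoxide of 11 | O1[C@@]2(COC(=O)c3ccccc3)[C@@H]4O[C@@H]4C[C@H](OC(=O)c3ccccc3)[C@H]2OC1(C)C | intermediate
13 | 6α-hydroxy-5β-phenylselanyl acetonide | O1[C@@]2(COC(=O)c3ccccc3)[C@H](O)[C@@H]([Se]c3ccccc3)C[C@H](OC(=O)c3ccccc3)[C@H]2OC1(C)C | intermediate
14 | selenoxide of 13 (not isolated; configuration at selenium undefined) | O1[C@@]2(COC(=O)c3ccccc3)[C@H](O)[C@@H]([Se](=O)c3ccccc3)C[C@H](OC(=O)c3ccccc3)[C@H]2OC1(C)C | intermediate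
15 | [3α-(benzoyloxy)-6α-hydroxy-1β,2β-(isopropylidenedioxy)cyclohex-4-en-1-yl]methyl benzoate | O1[C@@]2(COC(=O)c3ccccc3)[C@H](O)C=C[C@H](OC(=O)c3ccccc3)[C@H]2OC1(C)C | intermediate
16 | 6α-methanesulfonate of 15 | O1[C@@]2(COC(=O)c3ccccc3)[C@H](OS(C)(=O)=O)C=C[C@H](OC(=O)c3ccccc3)[C@H]2OC1(C)C | intermediate
17 | [3α-(benzoyloxy)-1β,2β-dihydroxy-6α-(methylsulfonyloxy)cyclohex-4-en-1-yl]methyl benzoate | O[C@@]1(COC(=O)c2ccccc2)[C@H](OS(C)(=O)=O)C=C[C@H](OC(=O)c2ccccc2)[C@H]1O | intermediate
18 | (−)-pipoxide, [(1R,2R,3S,6S)-3-(benzoyloxy)-2-hydroxy-7-oxabicyclo[4.1.0]hept-4-en-1-yl]methyl benzoate | O=C(OC[C@]12O[C@H]1C=C[C@H](OC(=O)c1ccccc1)[C@H]2O)c1ccccc1 | target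

**Step count and risks**

Total step count: 14. Longest linear sequence: 14 steps, from benzoic acid 1 to 18.

Steps most likely to fail:

1. Step 6. The catalyst may discriminate poorly between the enantiotopic alkenes, or the Lewis-acidic metal may trigger dehydrative aromatisation of the dienol before oxygen transfer. Fallback by known chemistry, setting out from 8: ordinary hydroxyl-directed epoxidation with V(O)(acac)2 (cat.) and tBuOOH in CH2Cl2 buffered with 2,6-lutidine at 0 °C should give the racemic syn-epoxy alcohol F1. Kinetic resolution follows by lipase-mediated hydrolysis of the primary benzoate (lipase B from Candida antarctica, pH 7 phosphate buffer–MTBE), which leaves one enantiomer as the ester and converts the other into the epoxy diol F2; the two are separated by chromatography. If the unreacted ester is the (1R,2R,3R) enantiomer it is 9 itself; if the wanted enantiomer is the one hydrolysed, F2 is re-benzoylated at its primary hydroxyl with 7 and pyridine. Either way the route is rejoined at 9.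

2. Step 9. Facial selectivity may be poor, because the α face carries the C7 benzoyloxymethyl group next to C6, and the peracid may react slowly with an alkene flanked by C–O bonds. Fallback, setting out from 11: K2CO3 in MeOH removes both benzoates to give the diol acetonide F3, whose C7 and C3 hydroxyls both sit on the α face and are both homoallylic to C5=C6. Vanadium-catalysed epoxidation (V(O)(acac)2, tBuOOH, CH2Cl2) is then directed by these hydroxyls to the α face and should give the α-epoxy diol acetonide F4. Benzoylation of both hydroxyls with 7, pyridine and DMAP returns to the route at 12.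

3. Step 14. Base-induced benzoyl migration from the C3 oxygen to the freed C2 oxygen (or from C7–O to C1–O) may compete with ring closure. Fallback, setting out from 17: the secondary C2 hydroxyl is masked selectively with TESOTf and 2,6-lutidine in CH2Cl2 at −78 °C to give the C2 triethylsilyl ether F5. Closure with DBU (or NaH in THF at 0 °C) then gives O2-triethylsilyl pipoxide F6 with no C2 alkoxide present. Desilylation with Et3N·3HF in THF under non-basic conditions returns to the route at 18.

**Further compounds**

F1 | step 6 | racemic syn-epoxy alcohol, (1R*,2R*,3R*)-1-(benzoyloxymethyl)-2,3-epoxycyclohex-5-en-1-ol (both enantiomers) | O[C@@]1(COC(=O)c2ccccc2)C=CC[C@H]2O[C@H]21.O[C@]1(COC(=O)c2ccccc2)C=CC[C@@H]2O[C@@H]21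
F2 | step 6 | epoxy diol, (1R,2R,3R)-2,3-epoxy-1-(hydroxymethyl)cyclohex-5-en-1-ol (drawn for the case in which the wanted enantiomer is the one hydrolysed) | O[C@@]1(CO)C=CC[C@H]2O[C@H]21
F3 | step 9 | diol acetonide, 3α-hydroxy-1-(hydroxymethyl)-1β,2β-(isopropylidenedioxy)cyclohex-5-ene | O1[C@@]2(CO)C=CC[C@H](O)[C@H]2OC1(C)C
F4 | step 9 | α-epoxy diol acetonide, 5α,6α-epoxide of F3 | O1[C@@]2(CO)[C@@H]3O[C@@H]3C[C@H](O)[C@H]2OC1(C)C
F5 | step 14 | C2 triethylsilyl ether of 17 | O[C@@]1(COC(=O)c2ccccc2)[C@H](OS(C)(=O)=O)C=C[C@H](OC(=O)c2ccccc2)[C@H]1O[Si](CC)(CC)CC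
F6 | step 14 | O2-triethylsilyl pipoxide | O=C(OC[C@]12O[C@H]1C=C[C@H](OC(=O)c1ccccc1)[C@H]2O[Si](CC)(CC)CC)c1ccccc1
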